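## Retrosynthetic overview

1. The only ring is a cyclohexene. Its C1=C2 bond (C1 bears CO2Me) lies between C6H2 and the oxygenated C3, so C3–C2–C1–C6 is the carbon chain of a diene. C4–C5, with its trans pair of oxygens, is what an (E)-alkene leaves behind.
2. Endgame: the C3 acetate comes from a C3 silyl ether. The C4 ester comes from a C4 acetate, which comes from a C4 acetyl group by Baeyer–Villiger oxidation with retention. The C5 ester is carried through from the start.
3. Key disconnection: C3–C4 and C5–C6 are cut together (retro-[4+2]) to a 1-silyloxy-3-carbomethoxy diene and an (E)-β-acyloxy enone. This one event forms the ring and its three stereocentres.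
4. Fragments: the diene comes from dimethoxyacetaldehyde by Wittig olefination, acetal hydrolysis and γ-silyl enolisation. The dienophile comes from (R)-2-methylbutanoic acid and butynone by conjugate addition.

Key step: step 5

Assumption: ring atoms carry shikimate numbering (C1 CO2Me, C3 OAc, C4 and C5 esters); the (R)-series of the catalyst is written on the basis of the α-C–H···O binding model for enones, the sense is to be checked on the first run by solvolysis of a sample of the Baeyer–Villiger product to methyl (−)-shikimate, and the equally available (S)-series is used if the sense is opposite.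

## Route

Step 1
Reactants: 1 2,2-dimethoxyacetaldehyde (60 wt% in water); 2 methyl 2-(triphenyl-λ5-phosphanylidene)propanoate
Product: 3 methyl (E)-4,4-dimethoxy-2-methylbut-2-enoate
Conditions: CH2Cl2, 23 °C
Reagents that add atoms: none
Why: Wittig olefination with a stabilised α-branched ylide, which tolerates the aqueous aldehyde and should place the acetal carbon trans to the ester, giving the (E)-trisubstituted enoate.

Step 2
Reactants: 3 methyl (E)-4,4-dimethoxy-2-methylbut-2-enoate
Product: 4 methyl (E)-2-methyl-4-oxobut-2-enoate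
Conditions: 1 M aq. HCl, acetone, 23 °C
Reagents that add atoms: water, O
Why: Acid-catalysed acetal hydrolysis, in which the methyl ester and the alkene geometry are not touched by dilute acid at room temperature.

Step 3
Reactants: 4 methyl (E)-2-methyl-4-oxobut-2-enoate
Product: 5 methyl (E)-4-(tert-butyldimethylsilyloxy)-2-methylidenebut-3-enoate
Conditions: TBSOTf (1.1 equiv), Et3N (1.5 equiv), Et2O, 0 °C; pentane filtration, kept cold and dilute, used at once
Reagents that add atoms: tert-butyldimethylsilyl trifluoromethanesulfonate (TBSOTf), CC(C)(C)[Si](C)(C)OS(=O)(=O)C(F)(F)F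
Why: Soft vinylogous (γ) enolisation of an enal to a silyl dienol ether: O-silylation by the triflate acidifies the C-methyl group that becomes C6, Et3N removes one of its protons, and reaction through the preferred s-trans enal should give the (E)-enol ether, which is used directly because its acrylate unit can add to a second molecule.

Step 4
Reactants: 6 (R)-2-methylbutanoic acid; 7 but-3-yn-2-one
Product: 8 (E)-3-oxobut-1-en-1-yl (R)-2-methylbutanoate
Conditions: DABCO (1,4-diazabicyclo[2.2.2]octane, 10 mol %), CH2Cl2, 0 → 23 °C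
Reagents that add atoms: none
Why: Amine-catalysed conjugate (oxa-Michael) addition of a carboxylic acid to an ynone, in which the carboxylate replaces the β-ammonium group by addition–elimination to give the favoured (E)-β-acyloxy enone, and the acid is never activated at its carbonyl group, so its α-stereocentre is not at risk.

Step 5
Reactants: 5 methyl (E)-4-(tert-butyldimethylsilyloxy)-2-methylidenebut-3-enoate (1.5 equiv); 8 (E)-3-oxobut-1-en-1-yl (R)-2-methylbutanoate
Product: 9 methyl (3R,4S,5R)-4-acetyl-3-(tert-butyldimethylsilyloxy)-5-{[(2R)-2-methylbutanoyl]oxy}cyclohex-1-ene-1-carboxylate (3,4-cis, 4,5-trans)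
Conditions: (3aR)-1-(2-methylphenyl)-3,3-diphenyltetrahydro-1H,3H-pyrrolo[1,2-c][1,3,2]oxazaborole (C24H24BNO, from (R)-α,α-diphenylprolinol, 20 mol %), HN(SO2CF3)2 (18 mol %), CH2Cl2, −78 → −40 °C; pH 7 buffer quench, short pad of deactivated silica
Reagents that add atoms: none
Why: The boron cation binds the ketone oxygen of 8, the most basic site because it is the carbonyl end of a vinylogous anhydride, and the lowered LUMO then meets the HOMO of 5 in a concerted but asynchronous suprafacial [4+2] cycloaddition in which C5–C6 forms ahead of C3–C4. The closest known reaction type is the catalytic enantioselective Diels–Alder reaction of acyclic enones with silyloxy dienes under N-protonated oxazaborolidines. The cyclohexene, the only ring of the target, is closed by intermolecular union of the four-carbon unit C3–C2–C1–C6 with the two-carbon unit C4–C5, and C1=C2 arises from the central bond of the diene. The step needs C6 to bond to C5 and not to C4, which the substrates secure twice: the silyloxy group at C3 puts the larger HOMO coefficient on C6 (ortho rule) and the ester at C1 ends up para to the acetyl group, while C5 is the β-carbon of the complexed enone. C3 and C4 become cis because the coordinated acetyl group sits endo under the (E)-silyloxy diene, and C4 and C5 become trans because the (E)-geometry of 8 is carried over suprafacially. The absolute sense comes from the catalyst, whose phenyl group covers one face of the s-trans enone held by the B–O bond and an α-C–H···O contact, so that 5 should reach the Re face of C4 and C5 and give 3R,4S,5R; the remote (R)-ester hardly steers but makes the minor facial isomer a separable diastereomer.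

Step 6
Reactants: 9 methyl (3R,4S,5R)-4-acetyl-3-(tert-butyldimethylsilyloxy)-5-{[(2R)-2-methylbutanoyl]oxy}cyclohex-1-ene-1-carboxylate
Product: 10 methyl (3R,4S,5R)-4-acetoxy-3-(tert-butyldimethylsilyloxy)-5-{[(2R)-2-methylbutanoyl]oxy}cyclohex-1-ene-1-carboxylate
Conditions: urea·H2O2, (CF3CO)2O, Na2HPO4, CH2Cl2, 0 °C
Reagents that add atoms: urea–hydrogen peroxide, OO.NC(N)=O (its oxygen is delivered as trifluoroperacetic acid, OOC(=O)C(F)(F)F)
Why: Baeyer–Villiger oxidation, in which the secondary ring carbon C4 migrates in preference to methyl and with retention of configuration, while the electron-poor C1=C2 enoate resists the peracid at 0 °C and the phosphate buffer protects the silyl ether and holds back β-elimination.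

Step 7
Reactants: 10 methyl (3R,4S,5R)-4-acetoxy-3-(tert-butyldimethylsilyloxy)-5-{[(2R)-2-methylbutanoyl]oxy}cyclohex-1-ene-1-carboxylate
Product: 11 methyl (3R,4S,5R)-3-(tert-butyldimethylsilyloxy)-4-hydroxy-5-{[(2R)-2-methylbutanoyl]oxy}cyclohex-1-ene-1-carboxylate
Conditions: K2CO3 (0.2 equiv), MeOH, −10 → 0 °C; pH 7 buffer
Reagents that add atoms: none
Why: Base-catalysed transesterification (Zemplén-type methanolysis) that distinguishes the unbranched acetate from the α-branched 2-methylbutanoate on steric grounds; exchange at the methyl ester is degenerate in methanol, and an O5→O4 acyl shift or some over-cleavage is harmless because step 8 puts the same acyl group on both oxygens.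

Step 8
Reactants: 11 methyl (3R,4S,5R)-3-(tert-butyldimethylsilyloxy)-4-hydroxy-5-{[(2R)-2-methylbutanoyl]oxy}cyclohex-1-ene-1-carboxylate; 6 (R)-2-methylbutanoic acid (1.5 equiv)
Product: 12 methyl (3R,4S,5R)-3-(tert-butyldimethylsilyloxy)-4,5-bis{[(2R)-2-methylbutanoyl]oxy}cyclohex-1-ene-1-carboxylate
Conditions: DCC (N,N'-dicyclohexylcarbodiimide, 1.5 equiv), DMAP (4-(dimethylamino)pyridine, 0.3 equiv), CH2Cl2, 0 → 23 °C
Reagents that add atoms: none
Why: Steglich esterification, which leaves the C4–O bond intact so that C4 keeps its configuration, and which should not epimerise a simple α-alkyl acid under carbodiimide/DMAP activation.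

Step 9
Reactants: 12 methyl (3R,4S,5R)-3-(tert-butyldimethylsilyloxy)-4,5-bis{[(2R)-2-methylbutanoyl]oxy}cyclohex-1-ene-1-carboxylate
Product: 13 methyl (3R,4R,5R)-3-hydroxy-4,5-bis{[(2R)-2-methylbutanoyl]oxy}cyclohex-1-ene-1-carboxylate (same spatial arrangement; the C4 descriptor changes through ligand ranking only)
Conditions: HF·pyridine, pyridine, THF, 0 → 23 °C (plastic vessel)
Reagents that add atoms: none
Why: Fluoride-driven desilylation in an acidic medium, where no alkoxide is formed and the cis O4→O3 acyl migration should therefore stay slow.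

Step 10
Reactants: 13 methyl (3R,4R,5R)-3-hydroxy-4,5-bis{[(2R)-2-methylbutanoyl]oxy}cyclohex-1-ene-1-carboxylate
Product: 14 methyl (3R,4S,5R)-3-acetoxy-4,5-bis{[(2R)-2-methylbutanoyl]oxy}cyclohex-1-ene-1-carboxylate (CNP0132712.1)
Conditions: Ac2O, pyridine, DMAP (cat.), CH2Cl2, 0 °C
Reagents that add atoms: acetic anhydride, CC(=O)OC(C)=O
Why: DMAP-catalysed acetylation of the allylic secondary alcohol, which with excess anhydride should outrun acyl migration and touches no stereocentre.

## Compound list

1 | 2,2-dimethoxyacetaldehyde | COC(OC)C=O | starting material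
2 | methyl 2-(triphenyl-λ5-phosphanylidene)propanoate | COC(=O)C(C)=P(c1ccccc1)(c1ccccc1)c1ccccc1 | starting material
3 | methyl (E)-4,4-dimethoxy-2-methylbut-2-enoate | COC(=O)/C(C)=C/C(OC)OC | intermediate
4 | methyl (E)-2-methyl-4-oxobut-2-enoate | COC(=O)/C(C)=C/C=O | intermediate
5 | methyl (E)-4-(tert-butyldimethylsilyloxy)-2-methylidenebut-3-enoate | C=C(C(=O)OC)/C=C/O[Si](C)(C)C(C)(C)C | intermediate
6 | (R)-2-methylbutanoic acid | CC[C@@H](C)C(=O)O | starting material
7 | but-3-yn-2-one | CC(=O)C#C | starting material
8 | (E)-3-oxobut-1-en-1-yl (R)-2-methylbutanoate | CC(=O)/C=C/OC(=O)[C@H](C)CC | intermediate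
9 | methyl (3R,4S,5R)-4-acetyl-3-(tert-butyldimethylsilyloxy)-5-{[(2R)-2-methylbutanoyl]oxy}cyclohex-1-ene-1-carboxylate | COC(=O)C1=C[C@@H](O[Si](C)(C)C(C)(C)C)[C@@H](C(C)=O)[C@H](OC(=O)[C@H](C)CC)C1 | intermediate
10 | methyl (3R,4S,5R)-4-acetoxy-3-(tert-butyldimethylsilyloxy)-5-{[(2R)-2-methylbutanoyl]oxy}cyclohex-1-ene-1-carboxylate | COC(=O)C1=C[C@@H](O[Si](C)(C)C(C)(C)C)[C@@H](OC(C)=O)[C@H](OC(=O)[C@H](C)CC)C1 | intermediate
11 | methyl (3R,4S,5R)-3-(tert-butyldimethylsilyloxy)-4-hydroxy-5-{[(2R)-2-methylbutanoyl]oxy}cyclohex-1-ene-1-carboxylate | COC(=O)C1=C[C@@H](O[Si](C)(C)C(C)(C)C)[C@@H](O)[C@H](OC(=O)[C@H](C)CC)C1 | intermediate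
12 | methyl (3R,4S,5R)-3-(tert-butyldimethylsilyloxy)-4,5-bis{[(2R)-2-methylbutanoyl]oxy}cyclohex-1-ene-1-carboxylate | COC(=O)C1=C[C@@H](O[Si](C)(C)C(C)(C)C)[C@@H](OC(=O)[C@H](C)CC)[C@H](OC(=O)[C@H](C)CC)C1 | intermediate
13 | methyl (3R,4R,5R)-3-hydroxy-4,5-bis{[(2R)-2-methylbutanoyl]oxy}cyclohex-1-ene-1-carboxylate | COC(=O)C1=C[C@@H](O)[C@@H](OC(=O)[C@H](C)CC)[C@H](OC(=O)[C@H](C)CC)C1 | intermediate
14 | methyl (3R,4S,5R)-3-acetoxy-4,5-bis{[(2R)-2-methylbutanoyl]oxy}cyclohex-1-ene-1-carboxylate | CC[C@@H](C)C(=O)O[C@@H]1[C@H](OC(C)=O)C=C(C(=O)OC)C[C@H]1OC(=O)[C@H](C)CC | target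

## Step count

- Total step count: 10
- Longest linear sequence: 9 (steps 1, 2, 3, 5, 6, 7, 8, 9, 10)

## Steps most likely to fail

**Step 5.** The ester-bearing diene is only moderately nucleophilic, and the donor-substituted enone is only moderately electrophilic. The union may therefore be slower than protodesilylation or self-cycloaddition of the diene. Facial selectivity on a β-heteroatom-substituted enone may also be poor.

The fallback sets out from 5 and 8 and gives up catalyst control. The cycloaddition is promoted by stoichiometric Me2AlCl, which also scavenges protic acid, in CH2Cl2 at −78 °C. Regiochemistry and endo orientation are substrate-borne, so two products are expected. One is 9. The other is its isomer with the antipodal ring, methyl (3S,4R,5S)-4-acetyl-3-(tert-butyldimethylsilyloxy)-5-{[(2R)-2-methylbutanoyl]oxy}cyclohex-1-ene-1-carboxylate F1. The resident (R)-ester makes the two diastereomers, so they can be separated by chromatography, here or after step 6. The route is rejoined at 9.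

**Step 6.** C4 is flanked by two oxygenated carbons and may migrate slowly. That leaves time for β-elimination of carboxylate and silanol with aromatisation, or for epoxidation of C1=C2.

The fallback sets out from 9 and replaces the peracid oxidation with an ozonolytic Criegee rearrangement:
- Non-basic Lombardo methylenation (Zn, CH2Br2, TiCl4, THF/CH2Cl2, 0 °C) takes the ketone in preference to the esters. It gives methyl (3R,4S,5R)-3-(tert-butyldimethylsilyloxy)-5-{[(2R)-2-methylbutanoyl]oxy}-4-(prop-1-en-2-yl)cyclohex-1-ene-1-carboxylate F2.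
- Ozone in CH2Cl2/MeOH at −78 °C attacks the electron-richer 1,1-disubstituted alkene. It gives the α-methoxy hydroperoxide methyl (3R,5R)-3-(tert-butyldimethylsilyloxy)-4-(2-hydroperoxy-2-methoxyethan-2-yl, i.e. 1-hydroperoxy-1-methoxyethyl)-5-{[(2R)-2-methylbutanoyl]oxy}cyclohex-1-ene-1-carboxylate F3.
- O-Acetylation (Ac2O, Et3N, DMAP, CH2Cl2, 23 → 40 °C) triggers migration of C4 to oxygen with retention. The route is rejoined at 10.

**Step 7.** The freed O4 alkoxide may pull the silyl group over from the cis O3, which would misplace the later acyl groups. The base may also start elimination along C6–C5.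

The fallback sets out from 10 and no longer differentiates the esters:
- Exhaustive solvolysis (NaOMe, MeOH, 23 °C, then methanolic HCl) gives methyl (−)-shikimate F4, which also serves as the configurational check.
- Butane-2,3-dione, HC(OMe)3 and camphorsulfonic acid in refluxing MeOH protect only the trans-diequatorial 4,5-diol. This gives methyl 4,5-O-[(2S,3S)-2,3-dimethoxybutane-2,3-diyl]shikimate F5.
- Ac2O/pyridine/DMAP gives its 3-acetate, methyl 3-O-acetyl-4,5-O-[(2S,3S)-2,3-dimethoxybutane-2,3-diyl]shikimate F6.
- CF3CO2H/H2O in CH2Cl2 at 0 °C releases methyl 3-O-acetylshikimate F7.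
- Double Steglich esterification with 6 (excess, DCC, DMAP, 0 °C) rejoins the route at 14.

## Further compounds

F1 | step 5 | methyl (3S,4R,5S)-4-acetyl-3-(tert-butyldimethylsilyloxy)-5-{[(2R)-2-methylbutanoyl]oxy}cyclohex-1-ene-1-carboxylate | COC(=O)C1=C[C@H](O[Si](C)(C)C(C)(C)C)[C@H](C(C)=O)[C@@H](OC(=O)[C@H](C)CC)C1
F2 | step 6 | methyl (3R,4S,5R)-3-(tert-butyldimethylsilyloxy)-5-{[(2R)-2-methylbutanoyl]oxy}-4-(prop-1-en-2-yl)cyclohex-1-ene-1-carboxylate | COC(=O)C1=C[C@@H](O[Si](C)(C)C(C)(C)C)[C@@H](C(C)=C)[C@H](OC(=O)[C@H](C)CC)C1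
F3 | step 6 | methyl 3-(tert-butyldimethylsilyloxy)-4-(1-hydroperoxy-1-methoxyethyl)-5-{[(2R)-2-methylbutanoyl]oxy}cyclohex-1-ene-1-carboxylate (ring as in 9, peroxy carbon as a mixture) | COC(=O)C1=C[C@@H](O[Si](C)(C)C(C)(C)C)[C@@H](C(C)(OC)OO)[C@H](OC(=O)[C@H](C)CC)C1
F4 | step 7 | methyl (3R,4S,5R)-3,4,5-trihydroxycyclohex-1-ene-1-carboxylate (methyl shikimate) | COC(=O)C1=C[C@@H](O)[C@@H](O)[C@H](O)C1
F5 | step 7 | methyl 4,5-O-[(2S,3S)-2,3-dimethoxybutane-2,3-diyl]shikimate | COC(=O)C1=C[C@@H](O)[C@H]2O[C@@](OC)(C)[C@](OC)(C)O[C@@H]2C1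
F6 | step 7 | methyl 3-O-acetyl-4,5-O-[(2S,3S)-2,3-dimethoxybutane-2,3-diyl]shikimate | COC(=O)C1=C[C@@H](OC(C)=O)[C@H]2O[C@@](OC)(C)[C@](OC)(C)O[C@@H]2C1
F7 | step 7 | methyl (3R,4S,5R)-3-acetoxy-4,5-dihydroxycyclohex-1-ene-1-carboxylate (methyl 3-O-acetylshikimate) | COC(=O)C1=C[C@@H](OC(C)=O)[C@@H](O)[C@H](O)C1
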